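**Strategy.** Everything rests on disconnecting the O1–C6 bond of the 1,2-dioxane ring (O1, O2, C3, C4, C5, C6). The feature exploited is the fully substituted ring carbon C6, which carries O1, an ethyl group, ring carbon C5 and the olefinic carbon C7. A C6–C7 epoxide stores the C6 configuration and, when opened at C6, leaves C7 as a primary alcohol that later becomes the aldehyde for chain attachment. In one acid-catalysed operation the C3 hydroperoxide attacks C6 with inversion, closing the ring and completing its three stereocentres. The cyclisation substrate is an open-chain (3S,4S)-3-hydroperoxide carrying the (S)-configured C6–C7 epoxide and a silyl-protected C1 hydroxyl.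

Key step: step 12

Remark on numbering: plakortide numbering is used for all intermediates (C1 = carboxyl carbon; ring O1–O2–C3–C4–C5–C6 with O2 on C3 and O1 on C6; C7–C14 = side chain), also where a systematic name would number differently.
Assumption: 2-methylenebutan-1-ol is made from 2-ethylacrolein; the tartrate, allylborane and ligand enantiomers are chosen from the empirical rules stated in the steps.

Step 1
Reactants: 1 2-ethylacrolein
Product: 2 2-methylenebutan-1-ol
Conditions: NaBH4, CeCl3·7H2O, MeOH, 0 °C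
Reagents that add atoms: none
Why: Luche reduction delivers hydride to the carbonyl carbon only (1,2-reduction) and leaves the 1,1-disubstituted alkene untouched; no stereocentre is formed.

Step 2
Reactants: 2 2-methylenebutan-1-ol
Product: 3 (S)-(2-ethyloxiran-2-yl)methanol
Conditions: Ti(OiPr)4 (5 mol%), L-(+)-diisopropyl tartrate (6 mol%), t-BuOOH, 4 Å molecular sieves, CH2Cl2, −20 °C
Reagents that add atoms: tert-butyl hydroperoxide, CC(C)(C)OO
Why: Sharpless asymmetric epoxidation, in which the titanium tartrate complex binds the allylic hydroxyl and delivers oxygen to one alkene face, L-(+)-tartrate giving the (S)-epoxide in the same sense in which allyl alcohol gives (S)-glycidol; this sets the quaternary centre that becomes C6 after inversion.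

Step 3
Reactants: 3 (S)-(2-ethyloxiran-2-yl)methanol
Product: 4 [(2R)-2-ethyloxiran-2-yl]methyl trifluoromethanesulfonate
Conditions: Tf2O, 2,6-lutidine, CH2Cl2, −78 °C; used at once
Reagents that add atoms: trifluoromethanesulfonic anhydride, O=S(=O)(OS(=O)(=O)C(F)(F)F)C(F)(F)F
Why: Sulfonylation of the primary alcohol under cold, buffered conditions leaves the oxirane intact, and the quaternary centre is untouched (its descriptor becomes R only because the ligand priorities change).

Step 4
Reactants: 5 butanal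
Product: 6 (2S)-N-[(E)-butylidene]-2-(methoxymethyl)pyrrolidin-1-amine (butanal SAMP hydrazone)
Conditions: SAMP, MgSO4, CH2Cl2, 0 °C → rt
Reagents that add atoms: (S)-1-amino-2-(methoxymethyl)pyrrolidine (SAMP), COC[C@@H]1CCCN1N
Why: Condensation of the aldehyde with the hydrazine gives the (E)-hydrazone that carries the chiral auxiliary for the alkylation.

Step 5
Reactants: 6 butanal SAMP hydrazone; 4 [(2R)-2-ethyloxiran-2-yl]methyl trifluoromethanesulfonate
Product: 8 (2S)-N-[(1E,2S)-2-ethyl-3-[(2S)-2-ethyloxiran-2-yl]propylidene]-2-(methoxymethyl)pyrrolidin-1-amine, via lithium azaenolate 7 (not isolated)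
Conditions: LiN(i-Pr)2, THF, 0 °C; then 4, −100 → −78 °C
Reagents that add atoms: none
Why: Enders SAMP-hydrazone alkylation, in which the chelated lithium azaenolate is alkylated on the face left open by the methoxymethyl group so that C4 is set as S under auxiliary control, while direct displacement of the far more reactive triflate (not opening of the oxirane) keeps the configuration of the future C6.

Step 6
Reactants: 8 alkylated SAMP hydrazone
Product: 9 (2S)-2-ethyl-3-[(2S)-2-ethyloxiran-2-yl]propanal
Conditions: O3, CH2Cl2, −78 °C; argon purge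
Reagents that add atoms: ozone, [O-][O+]=O
Why: Ozonolysis of the C=N bond releases the aldehyde under neutral conditions at low temperature, so the α-stereocentre C4 and the oxirane survive.

Step 7
Reactants: 9 (2S)-2-ethyl-3-[(2S)-2-ethyloxiran-2-yl]propanal
Product: 11 (4R,5S)-5-ethyl-6-[(2S)-2-ethyloxiran-2-yl]hex-1-en-4-ol, via borinate ester 10 (not isolated)
Conditions: (+)-Ipc2B(allyl) (from (−)-α-pinene), Et2O, −78 °C; then NaBO3·4H2O, THF–H2O, rt
Reagents that add atoms: (+)-B-allyldiisopinocampheylborane, C=CCB([C@H]1C[C@H]2C[C@@H]([C@@H]1C)C2(C)C)[C@H]1C[C@H]2C[C@@H]([C@@H]1C)C2(C)C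
Why: Brown allylation transfers the allyl group through a chair six-membered transition state under reagent control, the (+)-reagent attacking the Re face of this α-branched aldehyde to set C3 as R (the configuration that is inverted in step 11), and the mild perborate work-up cleaves the borinate without opening the oxirane.

Step 8
Reactants: 11 (4R,5S)-5-ethyl-6-[(2S)-2-ethyloxiran-2-yl]hex-1-en-4-ol
Product: 13 (3R,4S)-4-ethyl-5-[(2S)-2-ethyloxiran-2-yl]pentane-1,3-diol, via hydroxy aldehyde 12 (not isolated)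
Conditions: O3, NaHCO3, CH2Cl2–MeOH, −78 °C; then NaBH4, −78 °C → rt
Reagents that add atoms: ozone, [O-][O+]=O
Why: Ozonolysis with reductive borohydride work-up cleaves the terminal alkene and reduces the resulting aldehyde in the same flask, giving the 1,3-diol without any acid that could drive the C3 hydroxyl onto the oxirane.

Step 9
Reactants: 13 (3R,4S)-4-ethyl-5-[(2S)-2-ethyloxiran-2-yl]pentane-1,3-diol
Product: 14 (3R,4S)-1-[(tert-butyldiphenylsilyl)oxy]-4-ethyl-5-[(2S)-2-ethyloxiran-2-yl]pentan-3-ol
Conditions: TBDPSCl, imidazole, CH2Cl2, 0 °C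
Reagents that add atoms: tert-butyl(chloro)diphenylsilane, CC(C)(C)[Si](Cl)(c1ccccc1)c1ccccc1
Why: Silylation with the bulky chlorosilane is selective for the primary C1 hydroxyl and leaves the hindered secondary C3 hydroxyl free.

Step 10
Reactants: 14 (3R,4S)-1-[(tert-butyldiphenylsilyl)oxy]-4-ethyl-5-[(2S)-2-ethyloxiran-2-yl]pentan-3-ol
Product: 15 (3R,4S)-1-[(tert-butyldiphenylsilyl)oxy]-4-ethyl-5-[(2S)-2-ethyloxiran-2-yl]pentan-3-yl methanesulfonate
Conditions: MsCl, Et3N, CH2Cl2, −10 °C
Reagents that add atoms: methanesulfonyl chloride, CS(=O)(=O)Cl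
Why: Sulfonylation turns the C3 hydroxyl into a leaving group with retention, and a mesylate is chosen over a triflate so that the oxirane oxygen cannot expel it by neighbouring-group participation.

Step 11
Reactants: 15 C3 mesylate; 16 hydrogen peroxide
Product: 17 tert-butyl{[(3S,4S)-4-ethyl-5-[(2S)-2-ethyloxiran-2-yl]-3-hydroperoxypentyl]oxy}diphenylsilane
Conditions: 50% aq H2O2 (large excess), KOH, MeOH–THF, 0 °C → rt
Reagents that add atoms: hydrogen peroxide (16), OO
Why: SN2 displacement of the secondary mesylate by hydroperoxide anion, an α-effect nucleophile, proceeds with inversion and converts the (3R)-mesylate into the (3S)-hydroperoxide, the large excess of peroxide suppressing a second alkylation.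

Step 12
Reactants: 17 tert-butyl{[(3S,4S)-4-ethyl-5-[(2S)-2-ethyloxiran-2-yl]-3-hydroperoxypentyl]oxy}diphenylsilane
Product: 18 [(3S,4S,6R)-3-{2-[(tert-butyldiphenylsilyl)oxy]ethyl}-4,6-diethyl-1,2-dioxan-6-yl]methanol
Conditions: camphor-10-sulfonic acid (10 mol%), CH2Cl2, 0 °C
Reagents that add atoms: none
Why: The sulfonic acid protonates the oxirane oxygen, the C6–O bond lengthens at the carbon best able to carry positive charge, and the terminal oxygen of the C3 hydroperoxide attacks C6 from the face opposite the departing oxygen, which stays on C7 as the primary hydroxyl group. The closest known reaction type is the acid-promoted intramolecular opening of epoxides by hydroperoxides that gives 1,2-dioxanes and 1,2-dioxolanes. The 1,2-dioxane ring (O1, O2, C3–C6) is closed in the 6-exo-tet mode. The new C6 stereocentre is controlled by the substrate: backside attack is stereospecific, so the (S)-oxirane configuration installed in step 2 is converted with inversion into (6R), while C3 and C4 are not touched. The step needs regioselectivity for C6 over C7 and clean inversion; both are secured because C6 is the tertiary, electronically activated carbon and the exo site of a six-membered transition state (attack at C7 would need a seven-membered ring), and because the tethered nucleophile can capture the developing cation in a non-nucleophilic solvent at low temperature before it relaxes.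

Step 13
Reactants: 19 (E)-pent-2-enal
Product: 20 (3R,4E)-hept-4-en-3-ol
Conditions: Et2Zn, Ti(OiPr)4, (1S,2S)-N,N′-bis(trifluoromethanesulfonyl)cyclohexane-1,2-diamine (5 mol%), toluene, −20 °C; then 1 M HCl
Reagents that add atoms: diethylzinc, CC[Zn]CC
Why: Catalytic enantioselective 1,2-addition of diethylzinc to the enal under a chiral titanium bis(sulfonamide) complex, in which the (1S,2S)-ligand (the antipode of the one that gives (S)-1-phenylpropan-1-ol from benzaldehyde) should deliver ethyl to the face that gives the (R)-allylic alcohol.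

Step 14
Reactants: 20 (3R,4E)-hept-4-en-3-ol
Product: 22 ethyl (3R,4E)-3-ethylhept-4-enoate, via ketene acetal 21 (not isolated)
Conditions: MeC(OEt)3, EtCO2H (cat.), 135 °C, EtOH distilled off
Reagents that add atoms: triethyl orthoacetate, CC(OCC)(OCC)OCC
Why: Johnson–Claisen rearrangement through a chair transition state with the carbinol ethyl group equatorial transfers the (R)-carbinol configuration suprafacially to the new C10 centre (R) and forms the C11=C12 alkene as the E isomer.

Step 15
Reactants: 22 ethyl (3R,4E)-3-ethylhept-4-enoate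
Product: 23 (3R,4E)-3-ethylhept-4-en-1-ol
Conditions: LiAlH4, Et2O, 0 °C
Reagents that add atoms: none
Why: Hydride reduction of the ester gives the primary alcohol without touching the isolated alkene or C10.

Step 16
Reactants: 23 (3R,4E)-3-ethylhept-4-en-1-ol
Product: 24 (3E,5R)-5-ethyl-7-iodohept-3-ene
Conditions: I2, PPh3, imidazole, CH2Cl2, 0 °C → rt
Reagents that add atoms: iodine, II
Why: Appel-type iodination converts the primary alcohol into the iodide through an alkoxyphosphonium ion by SN2 at a carbon that is not a stereocentre.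

Step 17
Reactants: 24 (3E,5R)-5-ethyl-7-iodohept-3-ene
Product: 25 [(3R,4E)-3-ethylhept-4-en-1-yl]triphenylphosphonium iodide
Conditions: PPh3, MeCN, reflux
Reagents that add atoms: triphenylphosphine, c1ccc(cc1)P(c1ccccc1)c1ccccc1
Why: Quaternisation of triphenylphosphine by the primary iodide (SN2) gives the phosphonium salt that carries C8–C14.

Step 18
Reactants: 18 [(3S,4S,6R)-3-{2-[(tert-butyldiphenylsilyl)oxy]ethyl}-4,6-diethyl-1,2-dioxan-6-yl]methanol
Product: 26 (3S,4S,6R)-3-{2-[(tert-butyldiphenylsilyl)oxy]ethyl}-4,6-diethyl-1,2-dioxane-6-carbaldehyde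
Conditions: Dess–Martin periodinane, NaHCO3, CH2Cl2, 0 °C → rt
Reagents that add atoms: none
Why: Dess–Martin oxidation under buffered, non-basic conditions gives the C7 aldehyde, which cannot epimerise because C6 is quaternary; it is used directly.

Step 19
Reactants: 25 [(3R,4E)-3-ethylhept-4-en-1-yl]triphenylphosphonium iodide; 26 dioxane carbaldehyde
Product: 30 tert-butyl(2-{(3S,4S,6R)-4,6-diethyl-6-[(1Z,4R,5E)-4-ethyl-2-iodoocta-1,5-dien-1-yl]-1,2-dioxan-3-yl}ethoxy)diphenylsilane, via phosphorus ylide 27 (not isolated), via iodophosphonium iodide 28 (not isolated), via iodo ylide 29 (not isolated)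
Conditions: 25, NaN(SiMe3)2, THF, 0 °C; I2, −78 °C; NaN(SiMe3)2, −78 → −20 °C; then 26, −78 °C → rt
Reagents that add atoms: iodine, II
Why: Stork–Zhao-type Wittig olefination, in which the non-stabilised α-iodo ylide made by iodination and renewed deprotonation adds under kinetic control to give the (Z)-iodoalkene, placing the C9 chain trans to C6 as the target requires.

Step 20
Reactants: 30 (Z)-iodoalkene
Product: 31 tert-butyl(2-{(3S,4S,6R)-6-[(1E,4R,5E)-2,4-diethylocta-1,5-dien-1-yl]-4,6-diethyl-1,2-dioxan-3-yl}ethoxy)diphenylsilane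
Conditions: Et2Zn, Pd(P(t-Bu)3)2 (5 mol%), THF, 0 °C → rt
Reagents that add atoms: diethylzinc, CC[Zn]CC
Why: Negishi coupling (oxidative addition of zerovalent palladium into the carbon–iodine bond, transmetalation from zinc, reductive elimination) replaces iodine by ethyl with retention of alkene geometry to give the (7E)-alkene, the bulky phosphine making reductive elimination faster than β-hydride elimination under conditions mild enough for the O–O bond.

Step 21
Reactants: 31 silyl ether
Product: 32 2-{(3S,4S,6R)-6-[(1E,4R,5E)-2,4-diethylocta-1,5-dien-1-yl]-4,6-diethyl-1,2-dioxan-3-yl}ethan-1-ol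
Conditions: Bu4NF, AcOH (1:1), THF, 0 °C → rt
Reagents that add atoms: none
Why: Fluoride-mediated cleavage of the silyl ether, buffered with acetic acid so that no basic fluoride or alkoxide can trigger Kornblum–DeLaMare fragmentation of the peroxide.

Step 22
Reactants: 32 primary alcohol
Product: 34 Plakortide N, via aldehyde 33 (not isolated)
Conditions: TEMPO (20 mol%), PhI(OAc)2, MeCN–H2O (pH 7 buffer), rt
Reagents that add atoms: water, O
Why: Oxoammonium-mediated oxidation takes the primary alcohol to the aldehyde and, through its hydrate, on to the carboxylic acid at neutral pH, which spares both alkenes and the peroxide and avoids β-elimination of the ring oxygen.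

**Compound list**

1 | 2-ethylacrolein | C=C(CC)C=O | starting material
2 | 2-methylenebutan-1-ol | C=C(CC)CO | intermediate
3 | (S)-(2-ethyloxiran-2-yl)methanol | C1O[C@@]1(CC)CO | intermediate
4 | [(2R)-2-ethyloxiran-2-yl]methyl trifluoromethanesulfonate | C1O[C@@]1(CC)COS(=O)(=O)C(F)(F)F | intermediate
5 | butanal | CCCC=O | starting material
6 | (2S)-N-[(E)-butylidene]-2-(methoxymethyl)pyrrolidin-1-amine | CCC/C=N/N1CCC[C@H]1COC | intermediate
7 | lithium azaenolate of 6 (not isolated) | [Li]N(/C=C/CC)N1CCC[C@H]1COC | intermediate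
8 | (2S)-N-[(1E,2S)-2-ethyl-3-[(2S)-2-ethyloxiran-2-yl]propylidene]-2-(methoxymethyl)pyrrolidin-1-amine | C1O[C@@]1(CC)C[C@H](CC)/C=N/N1CCC[C@H]1COC | intermediate
9 | (2S)-2-ethyl-3-[(2S)-2-ethyloxiran-2-yl]propanal | C1O[C@@]1(CC)C[C@H](CC)C=O | intermediate
10 | (4R,5S)-5-ethyl-6-[(2S)-2-ethyloxiran-2-yl]hex-1-en-4-yl diisopinocampheylborinate (not isolated) | C1O[C@@]1(CC)C[C@H](CC)[C@H](OB([C@H]2C[C@H]3C[C@@H]([C@@H]2C)C3(C)C)[C@H]2C[C@H]3C[C@@H]([C@@H]2C)C3(C)C)CC=C | intermediate
11 | (4R,5S)-5-ethyl-6-[(2S)-2-ethyloxiran-2-yl]hex-1-en-4-ol | C1O[C@@]1(CC)C[C@H](CC)[C@H](O)CC=C | intermediate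
12 | (3R,4S)-4-ethyl-5-[(2S)-2-ethyloxiran-2-yl]-3-hydroxypentanal (not isolated) | C1O[C@@]1(CC)C[C@H](CC)[C@H](O)CC=O | intermediate
13 | (3R,4S)-4-ethyl-5-[(2S)-2-ethyloxiran-2-yl]pentane-1,3-diol | C1O[C@@]1(CC)C[C@H](CC)[C@H](O)CCO | intermediate
14 | (3R,4S)-1-[(tert-butyldiphenylsilyl)oxy]-4-ethyl-5-[(2S)-2-ethyloxiran-2-yl]pentan-3-ol | C1O[C@@]1(CC)C[C@H](CC)[C@H](O)CCO[Si](c1ccccc1)(c1ccccc1)C(C)(C)C | intermediate
15 | (3R,4S)-1-[(tert-butyldiphenylsilyl)oxy]-4-ethyl-5-[(2S)-2-ethyloxiran-2-yl]pentan-3-yl methanesulfonate | C1O[C@@]1(CC)C[C@H](CC)[C@H](OS(C)(=O)=O)CCO[Si](c1ccccc1)(c1ccccc1)C(C)(C)C | intermediate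
16 | hydrogen peroxide | OO | starting material
17 | tert-butyl{[(3S,4S)-4-ethyl-5-[(2S)-2-ethyloxiran-2-yl]-3-hydroperoxypentyl]oxy}diphenylsilane | C1O[C@@]1(CC)C[C@H](CC)[C@@H](OO)CCO[Si](c1ccccc1)(c1ccccc1)C(C)(C)C | intermediate
18 | [(3S,4S,6R)-3-{2-[(tert-butyldiphenylsilyl)oxy]ethyl}-4,6-diethyl-1,2-dioxan-6-yl]methanol | OC[C@@]1(CC)C[C@H](CC)[C@H](CCO[Si](c2ccccc2)(c2ccccc2)C(C)(C)C)OO1 | intermediate
19 | (E)-pent-2-enal | CC/C=C/C=O | starting material
20 | (3R,4E)-hept-4-en-3-ol | CC/C=C/[C@H](O)CC | intermediate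
21 | (3R,4E)-3-[(1-ethoxyethenyl)oxy]hept-4-ene (not isolated) | CC/C=C/[C@H](OC(=C)OCC)CC | intermediate
22 | ethyl (3R,4E)-3-ethylhept-4-enoate | CC/C=C/[C@H](CC)CC(=O)OCC | intermediate
23 | (3R,4E)-3-ethylhept-4-en-1-ol | CC/C=C/[C@H](CC)CCO | intermediate
24 | (3E,5R)-5-ethyl-7-iodohept-3-ene | CC/C=C/[C@H](CC)CCI | intermediate
25 | [(3R,4E)-3-ethylhept-4-en-1-yl]triphenylphosphonium iodide | CC/C=C/[C@H](CC)CC[P+](c1ccccc1)(c1ccccc1)c1ccccc1.[I-] | intermediate
26 | (3S,4S,6R)-3-{2-[(tert-butyldiphenylsilyl)oxy]ethyl}-4,6-diethyl-1,2-dioxane-6-carbaldehyde | O=C[C@@]1(CC)C[C@H](CC)[C@H](CCO[Si](c2ccccc2)(c2ccccc2)C(C)(C)C)OO1 | intermediate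
27 | [(3R,4E)-3-ethylhept-4-en-1-ylidene]triphenyl-λ5-phosphane (not isolated) | CC/C=C/[C@H](CC)CC=P(c1ccccc1)(c1ccccc1)c1ccccc1 | intermediate
28 | [(3R,4E)-3-ethyl-1-iodohept-4-en-1-yl]triphenylphosphonium iodide, both C1 epimers (not isolated) | CC/C=C/[C@H](CC)CC(I)[P+](c1ccccc1)(c1ccccc1)c1ccccc1.[I-] | intermediate
29 | [(3R,4E)-3-ethyl-1-iodohept-4-en-1-ylidene]triphenyl-λ5-phosphane (not isolated) | CC/C=C/[C@H](CC)CC(I)=P(c1ccccc1)(c1ccccc1)c1ccccc1 | intermediate
30 | tert-butyl(2-{(3S,4S,6R)-4,6-diethyl-6-[(1Z,4R,5E)-4-ethyl-2-iodoocta-1,5-dien-1-yl]-1,2-dioxan-3-yl}ethoxy)diphenylsilane | CC/C=C/[C@H](CC)C/C(I)=C/[C@@]1(CC)C[C@H](CC)[C@H](CCO[Si](c2ccccc2)(c2ccccc2)C(C)(C)C)OO1 | intermediate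
31 | tert-butyl(2-{(3S,4S,6R)-6-[(1E,4R,5E)-2,4-diethylocta-1,5-dien-1-yl]-4,6-diethyl-1,2-dioxan-3-yl}ethoxy)diphenylsilane | CC/C=C/[C@H](CC)C/C(CC)=C/[C@@]1(CC)C[C@H](CC)[C@H](CCO[Si](c2ccccc2)(c2ccccc2)C(C)(C)C)OO1 | intermediate
32 | 2-{(3S,4S,6R)-6-[(1E,4R,5E)-2,4-diethylocta-1,5-dien-1-yl]-4,6-diethyl-1,2-dioxan-3-yl}ethan-1-ol | CC/C=C/[C@H](CC)C/C(CC)=C/[C@@]1(CC)C[C@H](CC)[C@H](CCO)OO1 | intermediate
33 | 2-{(3S,4S,6R)-6-[(1E,4R,5E)-2,4-diethylocta-1,5-dien-1-yl]-4,6-diethyl-1,2-dioxan-3-yl}acetaldehyde (not isolated) | CC/C=C/[C@H](CC)C/C(CC)=C/[C@@]1(CC)C[C@H](CC)[C@H](CC=O)OO1 | intermediate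
34 | Plakortide N, 2-{(3S,4S,6R)-6-[(1E,4R,5E)-2,4-diethylocta-1,5-dien-1-yl]-4,6-diethyl-1,2-dioxan-3-yl}acetic acid | CC/C=C/[C@H](CC)C/C(=C/[C@@]1(CC)C[C@H](CC)[C@H](CC(=O)O)OO1)CC | target

**Step count.** Total: 22 steps (1–12 to the dioxane, 13–17 side chain, 18–22 endgame). Longest linear sequence: 16 steps from 2-ethylacrolein (steps 1–3, 5–12, 18–22).

**Steps most likely to fail**

Step 11. The intermolecular substitution at the β-branched secondary carbon C3 may be outrun by E2 elimination of the mesylate, by attack of hydroperoxide anion on the oxirane, by a second alkylation of the product, or by slow loss of the silyl ether in aqueous base. The fallback replaces aqueous hydrogen peroxide by a singly protected peroxide nucleophile in a dipolar aprotic medium. Ozonolysis of 2,3-dimethylbut-2-ene in methanol gives 2-methoxypropan-2-yl hydroperoxide F1. Setting out from mesylate 15, this reagent with CsOH·H2O in DMF should give the peroxyketal tert-butyl{[(3S,4S)-4-ethyl-5-[(2S)-2-ethyloxiran-2-yl]-3-[(2-methoxypropan-2-yl)peroxy]pentyl]oxy}diphenylsilane F2 with inversion at C3. Brief treatment with aqueous acetic acid in THF releases the hydroperoxide and the route is rejoined at 17.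

Step 12. Ionisation at C6 may run ahead of ring closure, which would erode the inversion at C6 or divert the cation into a 1,2-hydride shift (Meinwald rearrangement to the aldehyde). The fallback swaps the order in which the two C–O bonds are made, so that the ring is closed by a clean SN2 reaction at the secondary carbon. Setting out from mesylate 15, perhydrolysis of the oxirane at its tertiary carbon with ethereal H2O2 and catalytic H3PMo12O40 should give (3R,4S,6R)-1-[(tert-butyldiphenylsilyl)oxy]-4,6-diethyl-6-hydroperoxy-7-hydroxyheptan-3-yl methanesulfonate F3. Treatment with KOt-Bu and 18-crown-6 in THF then lets the tertiary hydroperoxide displace the C3 mesylate with inversion (6-exo-tet), which rejoins the route at 18.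

Step 19. Addition of the bulky α-iodo ylide to the neopentyl-type aldehyde may be slow, the ylide may lose iodine, and the Z selectivity may erode. The fallback lets a small, reactive ylide meet the hindered aldehyde and sets the alkene geometry in a palladium step. Setting out from aldehyde 26, Ramirez dibromomethylenation (CBr4, PPh3, CH2Cl2, 0 °C) should give tert-butyl{2-[(3S,4S,6R)-6-(2,2-dibromoethenyl)-4,6-diethyl-1,2-dioxan-3-yl]ethoxy}diphenylsilane F4. Zinc dust converts iodide 24 into [(3R,4E)-3-ethylhept-4-en-1-yl]zinc iodide F5. Trans-selective Negishi mono-alkylation of F4 with F5 (PdCl2(DPEphos), THF) replaces the bromine trans to C6 and should give tert-butyl(2-{(3S,4S,6R)-6-[(1Z,4R,5E)-2-bromo-4-ethylocta-1,5-dien-1-yl]-4,6-diethyl-1,2-dioxan-3-yl}ethoxy)diphenylsilane F6. Ethylation of F6 under the conditions of step 20 rejoins the route at 31.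

Further compounds
F1 | step 11 | 2-methoxypropan-2-yl hydroperoxide | COC(C)(C)OO
F2 | step 11 | tert-butyl{[(3S,4S)-4-ethyl-5-[(2S)-2-ethyloxiran-2-yl]-3-[(2-methoxypropan-2-yl)peroxy]pentyl]oxy}diphenylsilane | C1O[C@@]1(CC)C[C@H](CC)[C@@H](OOC(C)(C)OC)CCO[Si](c1ccccc1)(c1ccccc1)C(C)(C)C
F3 | step 12 | (3R,4S,6R)-1-[(tert-butyldiphenylsilyl)oxy]-4,6-diethyl-6-hydroperoxy-7-hydroxyheptan-3-yl methanesulfonate | OC[C@](CC)(OO)C[C@H](CC)[C@H](OS(C)(=O)=O)CCO[Si](c1ccccc1)(c1ccccc1)C(C)(C)C
F4 | step 19 | tert-butyl{2-[(3S,4S,6R)-6-(2,2-dibromoethenyl)-4,6-diethyl-1,2-dioxan-3-yl]ethoxy}diphenylsilane | BrC(Br)=C[C@@]1(CC)C[C@H](CC)[C@H](CCO[Si](c2ccccc2)(c2ccccc2)C(C)(C)C)OO1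
F5 | step 19 | [(3R,4E)-3-ethylhept-4-en-1-yl]zinc iodide | CC/C=C/[C@H](CC)CC[Zn]I
F6 | step 19 | tert-butyl(2-{(3S,4S,6R)-6-[(1Z,4R,5E)-2-bromo-4-ethylocta-1,5-dien-1-yl]-4,6-diethyl-1,2-dioxan-3-yl}ethoxy)diphenylsilane | CC/C=C/[C@H](CC)C/C(Br)=C/[C@@]1(CC)C[C@H](CC)[C@H](CCO[Si](c2ccccc2)(c2ccccc2)C(C)(C)C)OO1
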